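Everything rests on opening ring A at C1–C2, C2–C3 and C4–C5 while the depside ester stays in place. The key step exploits the ring A pattern: a free C2 hydroxyl beside the C1 ester, oxygen at C4 and propyl at C6. Irradiating an α-diazo enone that already carries ring B as its aryl ester triggers a Wolff shift (C5–C6) to a vinylketene. (Triisopropylsilyloxy)ethyne adds, and warming closes the benzene ring with the C2 oxygen free and the C4 oxygen silylated. The precursor is the ring B ester of (E)-3-(2-diazoacetyl)hex-2-enoic acid, built from glyoxylic acid, hexan-2-one and a phenol obtained by C–H borylation. Desilylation ends the route.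

Key step: step 9

Assumption: the target has no stereocentre, so only alkene geometry has to be controlled, and it disappears on aromatisation. Glyoxylic acid is used as its commercial monohydrate, and the organozinc, alkyllithium and lithium amide reagents as commercial solutions.

Step 1
Reactants: 1 methyl 2-bromo-6-methoxybenzoate; 2 n-propylzinc bromide (0.5 M in THF)
Product: 3 methyl 2-methoxy-6-propylbenzoate
Conditions: Pd(dppf)Cl2 (3 mol %), THF, 60 °C
Reagents that add atoms: none
Why: Negishi coupling, in which the ortho ester speeds oxidative addition of the aryl bromide to zerovalent palladium, the wide-bite dppf ligand favours reductive elimination over β-hydride loss from the primary propyl group, and the organozinc reagent leaves the methyl ester alone.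

Step 2
Reactants: 3 methyl 2-methoxy-6-propylbenzoate
Product: 5 methyl 4-hydroxy-2-methoxy-6-propylbenzoate, via pinacol boronate 4 (not isolated)
Conditions: [Ir(OMe)(cod)]2 (1.5 mol %), 4,4'-di-tert-butyl-2,2'-bipyridine (3 mol %), B2pin2 (1.0 equiv), THF, 80 °C; evaporate; 30% H2O2, NaOH (1 equiv), THF–H2O, 0 °C
Reagents that add atoms: bis(pinacolato)diboron, CC1(C)OB(OC1(C)C)B1OC(C)(C)C(C)(C)O1 (boryl group of 4); hydrogen peroxide, OO (phenol oxygen of 5)
Why: Sterically governed iridium-catalysed aromatic C–H borylation followed by boronate oxidation, where only C4–H of the 1,2,3-trisubstituted ring has no ortho neighbour, so boron and then oxygen should enter para to the ester, and the doubly ortho-flanked methyl ester resists cold alkaline peroxide.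

Step 3
Reactants: 6 glyoxylic acid; 7 hexan-2-one
Product: 8 (E)-3-acetylhex-2-enoic acid
Conditions: 85% H3PO4, 7 in excess, 80 °C; crystallise
Reagents that add atoms: none
Why: Acid-catalysed crossed aldol condensation, in which the ketone reacts through its more substituted enol at C3 with the non-enolisable aldehyde, and dehydration gives the conjugated keto acid whose E isomer (acetyl trans to carboxyl) is the open-chain crystallisable form, as known for butanone and its homologues.

Step 4
Reactants: 8 (E)-3-acetylhex-2-enoic acid; 5 methyl 4-hydroxy-2-methoxy-6-propylbenzoate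
Product: 9 3-methoxy-4-(methoxycarbonyl)-5-propylphenyl (E)-3-acetylhex-2-enoate
Conditions: DCC (1.1 equiv), DMAP (10 mol %), CH2Cl2, 0 °C to rt
Reagents that add atoms: none
Why: Steglich esterification, where carbodiimide activation with acyl transfer by DMAP lets the weakly nucleophilic single phenol of 5 be acylated under neutral conditions that leave the E enone and both methyl groups of ring B unchanged.

Step 5
Reactants: 9 3-methoxy-4-(methoxycarbonyl)-5-propylphenyl (E)-3-acetylhex-2-enoate
Product: 12 3-methoxy-4-(methoxycarbonyl)-5-propylphenyl (E)-3-(2-diazoacetyl)hex-2-enoate, via lithium enolate 10 (not isolated), via trifluoroacetyl diketone 11 (not isolated)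
Conditions: LiN(SiMe3)2 (1.1 equiv), THF, −78 °C (9 added to the base); CF3CO2CH2CF3, −78 °C; 5% HCl; then MsN3, Et3N, H2O (1 equiv), MeCN, rt
Reagents that add atoms: lithium hexamethyldisilazide, [Li]N([Si](C)(C)C)[Si](C)(C)C (lithium of 10); 2,2,2-trifluoroethyl trifluoroacetate, O=C(OCC(F)(F)F)C(F)(F)F (CF3CO group of 11); methanesulfonyl azide, CS(=O)(=O)N=[N+]=[N-] (N2 of 12)
Why: Detrifluoroacetylative diazo transfer (a Regitz-type transfer developed for enones), in which the ketone can be enolised only at its methyl group, trifluoroacetylation activates that carbon, and the sulfonyl azide delivers N2 with loss of the trifluoroacetyl group under amine base. This avoids diazomethane, which would add to the activated alkene.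

Step 6
Reactants: 13 triisopropylsilyl chloride; 14 tetrahydrofuran
Product: 16 triisopropyl(vinyloxy)silane, via lithium ethenolate 15 (not isolated)
Conditions: n-BuLi, 14 as solvent, rt, 16 h; then 13, DMPU, 0 °C to rt
Reagents that add atoms: n-butyllithium, [Li]CCCC (lithium of 15)
Why: Deprotonation of tetrahydrofuran next to oxygen and cycloreversion gives ethene and the acetaldehyde enolate free of any aldehyde, and the bulky chlorosilane reacts at oxygen (enolate O-silylation).

Step 7
Reactants: 16 triisopropyl(vinyloxy)silane
Product: 18 (Z)-(2-bromoethenyloxy)triisopropylsilane, via dibromo ether 17 (not isolated)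
Conditions: Br2, CH2Cl2, −78 °C; then Et3N, −78 °C to rt
Reagents that add atoms: bromine, BrBr
Why: Bromination–dehydrobromination of an enol ether, the sequence used for 2-bromovinyl alkyl and trimethylsilyl ethers. The bulky silyl group slows attack of bromide at silicon, and E2 loss of HBr from the α-bromo ether normally favours the cis (Z) isomer.

Step 8
Reactants: 18 (Z)-(2-bromoethenyloxy)triisopropylsilane
Product: 20 (triisopropylsilyloxy)ethyne, via lithium acetylide 19 (not isolated)
Conditions: LiN(iPr)2 (2.2 equiv), THF, −78 °C; then H2O, −78 to 0 °C; short-path distillation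
Reagents that add atoms: lithium diisopropylamide, [Li]N(C(C)C)C(C)C (lithium of 19)
Why: Classical alkynyl ether synthesis by dehydrobromination of a 2-bromovinyl ether, where H and Br are anti in the Z isomer so E2 elimination is easy, the second equivalent of base stores the product as its acetylide until the quench, and the triisopropylsilyl group tolerates cold hindered amide base.

Step 9
Reactants: 12 3-methoxy-4-(methoxycarbonyl)-5-propylphenyl (E)-3-(2-diazoacetyl)hex-2-enoate; 20 (triisopropylsilyloxy)ethyne
Product: 25 3-methoxy-4-(methoxycarbonyl)-5-propylphenyl 2-hydroxy-6-propyl-4-(triisopropylsilyloxy)benzoate, via vinylketene 21 (not isolated), via cyclobutenone 22 (not isolated), via dienylketene 23 (not isolated), via cyclohexadienone 24 (not isolated)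
Conditions: 20 (2.5 equiv), ClCH2CH2Cl, hν (365 nm LED, Pyrex), 5 °C, slow addition of 12; then dark, 80 °C
Reagents that add atoms: none
Why: Light of 365 nm expels N2 from 12 while the alkenyl group shifts from the carbonyl carbon to the former diazo carbon (photochemical Wolff rearrangement, new C5–C6 bond), so the old carbonyl carbon becomes the ketene carbon of 21. The electron-rich alkyne 20 adds across the ketene C=C in a (2+2) cycloaddition that makes C2–C3 and C4–C5 and gives the 3-silyloxy-4-alkenylcyclobutenone 22, which on warming opens in a reversible four-electron conrotatory step to dienylketene 23. Ring A closes by thermal disrotatory six-electron electrocyclisation of 23 between the ketene carbon and the ester-bearing alkene carbon (C1–C2), and the β-keto ester 24 enolises at once to the hydrogen-bonded salicylate 25. This is the diazo ketone version of the Danheiser benzannulation, an established entry to resorcinol monosilyl ethers from silyloxyalkynes, and no stereocentre survives because the single centres of racemic 22 and 24 are lost on aromatisation. The step needs regioselectivity in the cycloaddition, and the polarity of 20 supplies it: its unsubstituted nucleophilic carbon attacks the electrophilic ketene carbon, which puts the silyloxy group at C4 and the free hydroxyl at C2, and the ester on the alkene terminus makes the ketene more electrophilic still. Because acyl and ester groups are trans in 12, only hydrogen sits on the inner face of the triene terminus in 23; light above 350 nm addresses the diazo chromophore and not the aryl ester (no photo-Fries migration); and slow addition of 12 to excess 20 holds down dipolar addition of the diazo group to the activated alkene and acylation of the product phenol by the ketene.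

Step 10
Reactants: 25 3-methoxy-4-(methoxycarbonyl)-5-propylphenyl 2-hydroxy-6-propyl-4-(triisopropylsilyloxy)benzoate
Product: 26 3-methoxy-4-(methoxycarbonyl)-5-propylphenyl 2,4-dihydroxy-6-propylbenzoate (target)
Conditions: HF·pyridine, THF, 0 °C to rt
Reagents that add atoms: none
Why: Cleavage of an aryl silyl ether driven by Si–F bond formation, where the mildly acidic reagent spares the depside ester, the methyl ester and the methyl ether, and would also converge any material in which the silyl group ended up on the other ring A oxygen.

Compound list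
1 | methyl 2-bromo-6-methoxybenzoate | COC(=O)c1c(Br)cccc1OC | starting material
2 | n-propylzinc bromide | CCC[Zn]Br | starting material
3 | methyl 2-methoxy-6-propylbenzoate | CCCc1cccc(OC)c1C(=O)OC | intermediate
4 | methyl 2-methoxy-6-propyl-4-(4,4,5,5-tetramethyl-1,3,2-dioxaborolan-2-yl)benzoate | CCCc1cc(B2OC(C)(C)C(C)(C)O2)cc(OC)c1C(=O)OC | intermediate
5 | methyl 4-hydroxy-2-methoxy-6-propylbenzoate (ring B phenol) | CCCc1cc(O)cc(OC)c1C(=O)OC | intermediate
6 | glyoxylic acid | O=CC(=O)O | starting material
7 | hexan-2-one | CCCCC(C)=O | starting material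
8 | (E)-3-acetylhex-2-enoic acid | CCC/C(=C\C(=O)O)C(C)=O | intermediate
9 | 3-methoxy-4-(methoxycarbonyl)-5-propylphenyl (E)-3-acetylhex-2-enoate | CCC/C(=C\C(=O)Oc1cc(CCC)c(C(=O)OC)c(OC)c1)C(C)=O | intermediate
10 | kinetic lithium enolate of 9 (CH2=C(OLi) in place of the acetyl group, E alkene kept) | CCC/C(=C\C(=O)Oc1cc(CCC)c(C(=O)OC)c(OC)c1)C(=C)O[Li] | intermediate
11 | 3-methoxy-4-(methoxycarbonyl)-5-propylphenyl (E)-3-(4,4,4-trifluoro-3-oxobutanoyl)hex-2-enoate | CCC/C(=C\C(=O)Oc1cc(CCC)c(C(=O)OC)c(OC)c1)C(=O)CC(=O)C(F)(F)F | intermediate
12 | 3-methoxy-4-(methoxycarbonyl)-5-propylphenyl (E)-3-(2-diazoacetyl)hex-2-enoate | CCC/C(=C\C(=O)Oc1cc(CCC)c(C(=O)OC)c(OC)c1)C(=O)C=[N+]=[N-] | intermediate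
13 | triisopropylsilyl chloride | CC(C)[Si](Cl)(C(C)C)C(C)C | starting material
14 | tetrahydrofuran | C1CCOC1 | starting material
15 | lithium ethenolate (acetaldehyde lithium enolate) | [Li]OC=C | intermediate
16 | triisopropyl(vinyloxy)silane | C=CO[Si](C(C)C)(C(C)C)C(C)C | intermediate
17 | (1,2-dibromoethoxy)triisopropylsilane (racemic) | BrCC(Br)O[Si](C(C)C)(C(C)C)C(C)C | intermediate
18 | (Z)-(2-bromoethenyloxy)triisopropylsilane | Br/C=C\O[Si](C(C)C)(C(C)C)C(C)C | intermediate
19 | lithium (triisopropylsilyloxy)ethynide | [Li]C#CO[Si](C(C)C)(C(C)C)C(C)C | intermediate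
20 | (triisopropylsilyloxy)ethyne | C#CO[Si](C(C)C)(C(C)C)C(C)C | intermediate
21 | 3-methoxy-4-(methoxycarbonyl)-5-propylphenyl (2E)-5-oxo-3-propylpenta-2,4-dienoate (vinylketene) | CCC/C(=C\C(=O)Oc1cc(CCC)c(C(=O)OC)c(OC)c1)C=C=O | intermediate
22 | 3-methoxy-4-(methoxycarbonyl)-5-propylphenyl (E)-3-[4-oxo-2-(triisopropylsilyloxy)cyclobut-2-en-1-yl]hex-2-enoate (racemic) | CCC/C(=C\C(=O)Oc1cc(CCC)c(C(=O)OC)c(OC)c1)C2C(=O)C=C2O[Si](C(C)C)(C(C)C)C(C)C | intermediate
23 | 3-methoxy-4-(methoxycarbonyl)-5-propylphenyl (2E,4E)-7-oxo-3-propyl-5-(triisopropylsilyloxy)hepta-2,4,6-trienoate (dienylketene) | O=C=C/C(O[Si](C(C)C)(C(C)C)C(C)C)=C\C(CCC)=C\C(=O)Oc1cc(CCC)c(C(=O)OC)c(OC)c1 | intermediate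
24 | 3-methoxy-4-(methoxycarbonyl)-5-propylphenyl 2-oxo-6-propyl-4-(triisopropylsilyloxy)cyclohexa-3,5-diene-1-carboxylate (racemic) | CCCC1=CC(O[Si](C(C)C)(C(C)C)C(C)C)=CC(=O)C1C(=O)Oc2cc(CCC)c(C(=O)OC)c(OC)c2 | intermediate
25 | 3-methoxy-4-(methoxycarbonyl)-5-propylphenyl 2-hydroxy-6-propyl-4-(triisopropylsilyloxy)benzoate | CCCc1cc(O[Si](C(C)C)(C(C)C)C(C)C)cc(O)c1C(=O)Oc1cc(CCC)c(C(=O)OC)c(OC)c1 | intermediate
26 | 3-methoxy-4-(methoxycarbonyl)-5-propylphenyl 2,4-dihydroxy-6-propylbenzoate | CCCc1cc(O)cc(O)c1C(=O)Oc1cc(CCC)c(C(=O)OC)c(OC)c1 | target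

Total step count: 10.
Longest linear sequence: 6 steps (1, 2, 4, 5, 9, 10).

Steps most likely to fail

1. Step 9.
- What may go wrong: residual light absorption by the aryl ester with acyl migration; light-induced E-to-Z isomerisation of the activated alkene, after which the ketene can close onto the ester carbonyl instead of meeting the alkyne; dipolar addition of the diazo group to the alkene of a second molecule; and acylation of the product phenol by the ketene.
- Fallback: this abandons the annulation for a classical depside coupling. It sets out from 5 and comes back at 26.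
- BCl3 in CH2Cl2 at −10 °C cleaves the methyl ether next to the ester of 5 by chelation and should give methyl 2,4-dihydroxy-6-propylbenzoate F1.
- BnBr and K2CO3 in DMF give methyl 2,4-bis(benzyloxy)-6-propylbenzoate F2.
- KOH in aqueous DMSO at 90 °C gives 2,4-bis(benzyloxy)-6-propylbenzoic acid F3.
- (CF3CO)2O in toluene joins this acid to a second portion of 5 as 3-methoxy-4-(methoxycarbonyl)-5-propylphenyl 2,4-bis(benzyloxy)-6-propylbenzoate F4.
- H2 over Pd/C in EtOAc then gives 26.

2. Step 5.
- What may go wrong: conjugate addition of the enolate or of the amide base to the doubly activated alkene; competing deprotonation at the allylic CH2 of the propyl chain; and cleavage of the aryl ester by trifluoroethoxide or by the wet amine.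
- Fallback: this avoids any lithium enolate. It sets out from 9 and comes back at 12.
- TMSOTf and Et3N in CH2Cl2 at 0 °C enolise the ketone softly to 3-methoxy-4-(methoxycarbonyl)-5-propylphenyl (E)-3-[1-(trimethylsilyloxy)ethenyl]hex-2-enoate F5.
- NBS in THF at −78 °C gives 3-methoxy-4-(methoxycarbonyl)-5-propylphenyl (E)-3-(2-bromoacetyl)hex-2-enoate F6.
- N,N'-ditosylhydrazine and DBU in THF at 0 °C replace bromide by the hydrazine nitrogen and eliminate two sulfinates to give 12.

3. Step 8 (with its feeder, step 7).
- What may go wrong: attack at silicon with loss of the silyl group; silyl transfer from oxygen to carbon in the lithiated alkyne; acid-catalysed hydration during work-up; and evaporation losses of the small alkyne.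
- Fallback: this replaces the silyl ynol ether by an alkyl one made by the trichloroethene route. It sets out from 12 and comes back at 26.
- BnOH, KH and trichloroethene in THF give benzyl (E)-1,2-dichloroethenyl ether F7.
- n-BuLi (2.2 equiv) at −78 °C followed by MeOH gives benzyl ethynyl ether F8.
- This alkyne is irradiated with 12 as in step 9. The excess alkyne is stripped off in vacuo before the warm stage because it rearranges on heating. The product should be 3-methoxy-4-(methoxycarbonyl)-5-propylphenyl 4-(benzyloxy)-2-hydroxy-6-propylbenzoate F9.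
- H2 over Pd/C in EtOAc gives 26.

Further compounds
F1 | step 9 | methyl 2,4-dihydroxy-6-propylbenzoate | CCCc1cc(O)cc(O)c1C(=O)OC
F2 | step 9 | methyl 2,4-bis(benzyloxy)-6-propylbenzoate | CCCc1cc(OCc2ccccc2)cc(OCc2ccccc2)c1C(=O)OC
F3 | step 9 | 2,4-bis(benzyloxy)-6-propylbenzoic acid | CCCc1cc(OCc2ccccc2)cc(OCc2ccccc2)c1C(=O)O
F4 | step 9 | 3-methoxy-4-(methoxycarbonyl)-5-propylphenyl 2,4-bis(benzyloxy)-6-propylbenzoate | CCCc1cc(OCc2ccccc2)cc(OCc2ccccc2)c1C(=O)Oc1cc(CCC)c(C(=O)OC)c(OC)c1
F5 | step 5 | 3-methoxy-4-(methoxycarbonyl)-5-propylphenyl (E)-3-[1-(trimethylsilyloxy)ethenyl]hex-2-enoate | CCC/C(=C\C(=O)Oc1cc(CCC)c(C(=O)OC)c(OC)c1)C(=C)O[Si](C)(C)C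
F6 | step 5 | 3-methoxy-4-(methoxycarbonyl)-5-propylphenyl (E)-3-(2-bromoacetyl)hex-2-enoate | CCC/C(=C\C(=O)Oc1cc(CCC)c(C(=O)OC)c(OC)c1)C(=O)CBr
F7 | step 8 | benzyl (E)-1,2-dichloroethenyl ether | Cl/C=C(/Cl)OCc1ccccc1
F8 | step 8 | benzyl ethynyl ether | C#COCc1ccccc1
F9 | step 8 | 3-methoxy-4-(methoxycarbonyl)-5-propylphenyl 4-(benzyloxy)-2-hydroxy-6-propylbenzoate | CCCc1cc(OCc2ccccc2)cc(O)c1C(=O)Oc1cc(CCC)c(C(=O)OC)c(OC)c1
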